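The numbers in the tables were generated by integration from invented constants; scatter was added.

**Early minutes.** In the early minutes you can compare the flasks straight from their readings. The Friday's run, with half the catalyst, holds 16.67 mM at 22 min, and the Saturday's run held 16.29 mM at 11 min, so the clock follows the catalyst.

| flask | substrate | free catalyst | time |
|---|---|---|---|
| Saturday's | 80.0 mM | 0.160 mM |  |
| Thursday's | 32.0 mM | 0.160 mM |  |
| Tuesday's | 40.0 mM | 0.160 mM |  |
| Friday's | 80.0 mM | 0.0800 mM |  |
| Sunday's | 17.0 mM | 0.160 mM | 78 min |

- Saturday's run (time / min: [target] / mM): 3.1: 5.20; 5.9: 9.40; 11: 16.29; 22: 29.35; 41: 44.33; 78: 59.06
- Thursday's run (time / min: [target] / mM): 3.1: 2.17; 5.9: 3.24; 11: 6.52; 22: 10.62; 41: 16.18; 78: 21.45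
- Tuesday's run (time / min: [target] / mM): 3.1: 2.42; 5.9: 4.58; 11: 8.70; 22: 14.20; 41: 21.10; 78: 28.06
- Friday's run (time / min: [target] / mM): 3.1: 2.51; 5.9: 5.17; 11: 8.45; 22: 16.67; 41: 27.18; 78: 42.96

(scatter of a reading: 0.2 mM)

* the exponent of [free catalyst] in the starting rate at the charge of the Saturday's run (at the point where two percent of the substrate have become target)
* the exponent of [substrate] in the starting rate at the charge of the Saturday's run (at the point where two percent of the substrate have become target) (one fixed amount of target, the same in the runs compared)
* the Thursday's run starts with 48.0 mM less of substrate than the Saturday's run, and with no target. Compared where both hold the same amount of substrate, once fifteen percent of what the Thursday's run was charged with has turned into target, is the Thursday's run faster, slower or alike (within a tenth)?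
* target in the Sunday's run at 78 min, as a share of the substrate charged
* which of these the readings show (the product kills the catalyst / the substrate kills the catalyst / the product ties up the catalyst / nothing beyond the main steps / the product speeds the reaction)

- Overall: substrate -> target, with free catalyst as catalyst.
- Constant volume, constant temperature.
- Readings of a species count what is bound in complexes too.
- An order is taken over about fifteen percent of the charge, up and down.

**Middle rung.** The next rung is the mean first-order constant of a run: the logarithm of the charge over the charge minus the target made, divided by the time. At 11 min it reads 0.0207 /min in the Saturday's run, 0.0223 /min in the Tuesday's run and 0.0207 /min in the Thursday's run, and these readings do not rise or fall in step with the charge.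

**Last rung.** At 78 min the same constant reads 0.0142 /min in the Thursday's run, 0.0155 /min in the Tuesday's run and 0.0172 /min in the Saturday's run, each lower than its reading at 11 min, and now they order themselves by charge. Take one plus the logarithm of the ratio of two such constants over the logarithm of the ratio of their charges: from the Thursday's to the Tuesday's run this gives 1.38, the late order. It is a rough reading, and the Sunday's charge of 17.0 mM lies below the Thursday's 32.0 mM, but my own reckoning uses it: scaling the Thursday's constant to the Sunday's charge with the late order, I expect 58.1%.

**The forecast.** It gives order 1 in catalyst, 0.97 in substrate, the Thursday's run faster, 60% for the Sunday's run, and this verdict: the product ties up the catalyst. It warns: “That trend is not fully explained by simple inhibition”. My 58.1% for the Sunday's run is lower than its figure.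

**The flask.** At the Saturday's charge the order in catalyst is 1.0, and the order in substrate is 0.77, which is lower than forecast. The Thursday's run is faster, the Sunday's run reaches 58.7%, and the verdict is the product ties up the catalyst.

    free catalyst + substrate ⇌ catalyst-substrate complex, settled at all times (31.60 /M)
    catalyst-substrate complex + substrate ⇌ doubly bound catalyst, settled at all times (13.10 /M)
    doubly bound catalyst → target + catalyst-substrate complex (24.30 /min)
    free catalyst + target ⇌ catalyst-product complex, settled at all times (16.50 /M)

The binding of free catalyst and target moves the readings by 7.4 times the scatter. Between the Thursday's and the Sunday's run, where the Sunday's mean constant is 0.0113 /min, the late order is 1.36, lower than the 1.38 between the Thursday's and the Tuesday's run.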